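The dihydrofuran ring is cut at C3–C3a and O1–C7a, giving an aryl iodide (iodine on C7a, free C–H on C3a, C7 already bearing the pyranonylmethyl arm) and an enantiopure terminal oxirane. A Pd/norbornene (Catellani-type) annulation stitches both bonds in one operation: the oxirane CH2 alkylates C3a, its oxygen then displaces palladium at C7a, and the oxirane stereocentre becomes C2 untouched. The step exploits the adjacency of C3a and C7a and the blocking substituent on C7, which allows exactly one ortho relay. The 1,1-disubstituted alkene is masked as a β-silyl silyl ether so the oxirane is not allylic; acid finally removes the MOM groups and unveils the alkene (Peterson).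

Key step: step 11

Remark: the stereocentre is read as (R) at C2 of the 2,3-dihydrobenzofuran; compounds 20–22 are mixtures of epimers at the silyl-substituted carbinol carbon, which becomes sp2 in step 12, and the pyranone is taken to be protected at O-4 (an O-2 isomer would converge in step 12).

Step 1
Reactants: 1 1-(2,6-dimethoxyphenyl)ethanone
Product: 3 1-(4-iodo-2,6-dimethoxyphenyl)ethanone, via arylboronate 2 (not isolated)
Conditions: B2pin2 (1.0 equiv), [Ir(OMe)(cod)]2 (1.5 mol%), dtbpy (3 mol%), THF, 80 °C; evaporate; then KI (1.5 equiv), CuI (10 mol%), 1,10-phenanthroline (20 mol%), MeOH/H2O 4:1, air, 80 °C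
Reagents that add atoms: potassium iodide, [K+].[I-]
Why: Ir-catalysed C–H borylation is sterically governed and should borylate the only ring C–H without an ortho substituent (C4, meta to both methoxy groups), and Cu-mediated iododeboronation then places iodine on that carbon, a position that electrophilic iodination cannot reach.

Step 2
Reactants: 3 1-(4-iodo-2,6-dimethoxyphenyl)ethanone
Product: 4 1-(2,6-dihydroxy-4-iodophenyl)ethanone
Conditions: BBr3 (3 equiv), CH2Cl2, −78 °C → rt; H2O
Reagents that add atoms: none
Why: BBr3 cleaves aryl methyl ethers (Lewis acid-mediated demethylation), both of which are activated by chelation to the ortho acetyl group, while the aryl iodide and the ketone are inert.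

Step 3
Reactants: 5 methyl 3-oxopentanoate; 6 N-methoxy-N-methylpropanamide
Product: 8 methyl 4-methyl-3,5-dioxoheptanoate, via dianion 7 (not isolated)
Conditions: NaH (1.1 equiv), THF, 0 °C; n-BuLi (1.05 equiv), 0 °C; then 6, 0 °C → rt; aq. HCl
Reagents that add atoms: none
Why: Acylation of a β-keto ester dianion at its more basic γ-carbon with a Weinreb amide, whose tetrahedral adduct prevents over-addition, should give the 3,5-diketo ester.

Step 4
Reactants: 8 methyl 4-methyl-3,5-dioxoheptanoate
Product: 9 6-ethyl-4-hydroxy-5-methyl-2H-pyran-2-one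
Conditions: DBU (1 equiv), toluene, reflux; aq. HCl
Reagents that add atoms: none
Why: Base-mediated enol lactonisation of a 3,5-diketo ester (6-exo-trig acyl substitution with loss of methanol) is the standard entry to 4-hydroxy-2-pyranones.

Step 5
Reactants: 9 6-ethyl-4-hydroxy-5-methyl-2H-pyran-2-one; 4 1-(2,6-dihydroxy-4-iodophenyl)ethanone
Product: 12 3-[(3-acetyl-2,4-dihydroxy-6-iodophenyl)methyl]-6-ethyl-4-hydroxy-5-methyl-2H-pyran-2-one, via Mannich base 10 (not isolated), via pyranone methide 11 (not isolated)
Conditions: 9, Eschenmoser's salt (1.0 equiv), MeCN, rt; then 4 (2.5 equiv, excess recovered), 70 °C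
Reagents that add atoms: N,N-dimethylmethyleneiminium iodide (Eschenmoser's salt), C=[N+](C)C.[I-]
Why: Mannich reaction at the nucleophilic C3 of the pyranone and loss of dimethylamine give the methide 11, which the symmetric resorcinol 4 should trap by conjugate addition through the carbon ortho to one hydroxyl and para to the other (Mannich/Michael methylene bridging), pre-formation of 10 and excess 4 suppressing pyranone dimer and double alkylation.

Step 6
Reactants: 12 3-[(3-acetyl-2,4-dihydroxy-6-iodophenyl)methyl]-6-ethyl-4-hydroxy-5-methyl-2H-pyran-2-one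
Product: 13 3-{[3-acetyl-6-iodo-2,4-bis(methoxymethoxy)phenyl]methyl}-6-ethyl-4-(methoxymethoxy)-5-methyl-2H-pyran-2-one
Conditions: MOMCl (6 equiv), i-Pr2NEt (8 equiv), CH2Cl2/DMF, 0 → 40 °C
Reagents that add atoms: chloromethyl methyl ether, COCCl
Why: Williamson-type O-alkylation of the two phenols and the acidic pyranone enol masks every acidic OH group, which would otherwise quench or ligate the Pd/norbornene catalyst.

Step 7
Reactants: 14 5-bromo-2-methylpent-2-ene; 15 acrolein
Product: 17 rac-7-methylocta-1,6-dien-3-ol, via Grignard reagent 16 (not isolated)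
Conditions: Mg, THF, rt → 40 °C; then 15, −78 → 0 °C; aq. NH4Cl
Reagents that add atoms: none
Why: Grignard 1,2-addition to acrolein at low temperature should give the racemic secondary allylic alcohol.

Step 8
Reactants: 17 rac-7-methylocta-1,6-dien-3-ol
Product: 18 (1S)-5-methyl-1-[(2R)-oxiran-2-yl]hex-4-en-1-ol
Conditions: Ti(Oi-Pr)4 (10 mol%), L-(+)-diisopropyl tartrate (15 mol%), t-BuOOH (0.55 equiv), 4 Å MS, CH2Cl2, −20 °C; stopped near half conversion
Reagents that add atoms: tert-butyl hydroperoxide, CC(C)(C)OO
Why: Sharpless kinetic resolution (hydroxyl-directed Ti/tartrate epoxidation): with L-(+)-DIPT the (S)-alcohol should react fast and give the anti (erythro) epoxy alcohol, which sets the (R) oxirane carbon by reagent control and leaves the remote trisubstituted alkene and the slow (R)-alcohol (separated) untouched.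

Step 9
Reactants: 18 (1S)-5-methyl-1-[(2R)-oxiran-2-yl]hex-4-en-1-ol
Product: 19 5-methyl-1-[(2R)-oxiran-2-yl]hex-4-en-1-one
Conditions: TPAP (5 mol%), NMO (1.5 equiv), 4 Å MS, CH2Cl2, rt
Reagents that add atoms: none
Why: Ley–Griffith oxidation is neutral and should convert the secondary alcohol into the ketone without touching the oxirane, its stereocentre or the alkene.

Step 10
Reactants: 19 5-methyl-1-[(2R)-oxiran-2-yl]hex-4-en-1-one
Product: 21 trimethyl({6-methyl-2-[(2R)-oxiran-2-yl]-1-(trimethylsilyl)hept-5-en-2-yl}oxy)silane, via lithium alkoxide 20 (not isolated)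
Conditions: Me3SiCH2Li (1.2 equiv), THF, −78 °C; then Me3SiCl (1.5 equiv), −78 °C → rt
Reagents that add atoms: (trimethylsilyl)methyllithium, [Li]C[Si](C)(C)C; chlorotrimethylsilane, C[Si](C)(C)Cl
Why: 1,2-Addition of the weakly basic α-silyl organolithium to the ketone outruns oxirane opening at −78 °C, and the lithium β-silyl alkoxide, which does not undergo Peterson elimination, is capped as its trimethylsilyl ether, the new carbinol centre forming as an inconsequential mixture of epimers.

Step 11
Reactants: 13 3-{[3-acetyl-6-iodo-2,4-bis(methoxymethoxy)phenyl]methyl}-6-ethyl-4-(methoxymethoxy)-5-methyl-2H-pyran-2-one; 21 trimethyl({6-methyl-2-[(2R)-oxiran-2-yl]-1-(trimethylsilyl)hept-5-en-2-yl}oxy)silane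
Product: 22 1-[(2R)-7-{[6-ethyl-4-(methoxymethoxy)-5-methyl-2-oxo-2H-pyran-3-yl]methyl}-4,6-bis(methoxymethoxy)-2-[6-methyl-1-(trimethylsilyl)-2-(trimethylsilyloxy)hept-5-en-2-yl]-2,3-dihydro-1-benzofuran-5-yl]ethanone
Conditions: Pd(OAc)2 (10 mol%), XPhos (20 mol%), 5-norbornene-2-carboxylic acid (50 mol%), K2CO3 (2.5 equiv), 21 (2 equiv), NMP, 80 °C, Ar
Reagents that add atoms: none
Why: Pd(0) inserts into the C–I bond at the carbon that becomes C7a, norbornene carbopalladation and palladation of the single free ortho C–H (future C3a) give an aryl–norbornyl palladacycle, which opens the oxirane at its CH2 terminus (SN2-type oxidative addition to Pd(IV), then C(sp2)–C(sp3) reductive elimination: C3–C3a), and once both ortho positions are substituted norbornene is expelled by β-carbon elimination and the tethered alkoxide forms O1–C7a by C–O reductive elimination. The closest known reaction type is the Pd/norbornene (Catellani-type) annulation of ortho-substituted aryl iodides with terminal epoxides to 2,3-dihydrobenzofurans. The dihydrofuran ring is closed in the last event as a formal 5-exo attack of the alkoxide oxygen on C7a through a six-membered aryl–Pd–alkoxide chelate, so that overall the three-membered oxirane is enlarged to the five-membered ring by insertion of the C3a–C7a unit into its CH2–O bond. No stereocentre is created: C2 is the oxirane CH, whose bonds to O, H and the side chain are never broken, so its (R) configuration should be carried over with retention, and the epimeric silyloxy carbon becomes sp2 in step 12. The step needs one and only one ortho alkylation (secured by the pyranonylmethyl group on C7, which leaves a single ortho C–H and enforces norbornene extrusion), attack at the oxirane CH2 and not at CH (secured by the quaternary carbon next to CH), and an oxirane that Pd(0) cannot ionise (secured by masking the 1,1-disubstituted alkene as a β-silyl silyl ether, so that no allylic C–O bond is present).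

Step 12
Reactants: 22 1-[(2R)-7-{[6-ethyl-4-(methoxymethoxy)-5-methyl-2-oxo-2H-pyran-3-yl]methyl}-4,6-bis(methoxymethoxy)-2-[6-methyl-1-(trimethylsilyl)-2-(trimethylsilyloxy)hept-5-en-2-yl]-2,3-dihydro-1-benzofuran-5-yl]ethanone
Product: 23 3-{[(2R)-5-acetyl-4,6-dihydroxy-2-(6-methylhepta-1,5-dien-2-yl)-2,3-dihydro-1-benzofuran-7-yl]methyl}-6-ethyl-4-hydroxy-5-methyl-2H-pyran-2-one
Conditions: HCl (1.25 M in MeOH), THF, 0 °C → rt
Reagents that add atoms: none
Why: Methanolic acid should cleave the three MOM acetals and the O–SiMe3 ether and then trigger acid-mediated Peterson elimination (anti loss of the β-silyl group), which can only give the 1,1-disubstituted alkene, C2 not being touched.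

Compound list
1 | 1-(2,6-dimethoxyphenyl)ethanone | CC(=O)c1c(OC)cccc1OC | starting material
2 | 1-[2,6-dimethoxy-4-(4,4,5,5-tetramethyl-1,3,2-dioxaborolan-2-yl)phenyl]ethanone (formed in situ) | CC(=O)c1c(OC)cc(cc1OC)B1OC(C)(C)C(C)(C)O1 | intermediate
3 | 1-(4-iodo-2,6-dimethoxyphenyl)ethanone | CC(=O)c1c(OC)cc(I)cc1OC | intermediate
4 | 1-(2,6-dihydroxy-4-iodophenyl)ethanone | CC(=O)c1c(O)cc(I)cc1O | intermediate
5 | methyl 3-oxopentanoate | CCC(=O)CC(=O)OC | starting material
6 | N-methoxy-N-methylpropanamide | CCC(=O)N(C)OC | starting material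
7 | sodium lithium dienolate (dianion) of methyl 3-oxopentanoate (formed in situ) | CC=C([O-])C=C([O-])OC.[Na+].[Li+] | intermediate
8 | methyl 4-methyl-3,5-dioxoheptanoate (racemic, enolisable) | CCC(=O)C(C)C(=O)CC(=O)OC | intermediate
9 | 6-ethyl-4-hydroxy-5-methyl-2H-pyran-2-one | CCc1oc(=O)cc(O)c1C | intermediate
10 | 3-[(dimethylamino)methyl]-6-ethyl-4-hydroxy-5-methyl-2H-pyran-2-one (formed in situ) | CCc1oc(=O)c(CN(C)C)c(O)c1C | intermediate
11 | 6-ethyl-5-methyl-3-methylidene-2H-pyran-2,4(3H)-dione (formed in situ) | CCC1=C(C)C(=O)C(=C)C(=O)O1 | intermediate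
12 | 3-[(3-acetyl-2,4-dihydroxy-6-iodophenyl)methyl]-6-ethyl-4-hydroxy-5-methyl-2H-pyran-2-one | CC(=O)c1c(O)cc(I)c(Cc2c(O)c(C)c(CC)oc2=O)c1O | intermediate
13 | 3-{[3-acetyl-6-iodo-2,4-bis(methoxymethoxy)phenyl]methyl}-6-ethyl-4-(methoxymethoxy)-5-methyl-2H-pyran-2-one | CC(=O)c1c(OCOC)cc(I)c(Cc2c(OCOC)c(C)c(CC)oc2=O)c1OCOC | intermediate
14 | 5-bromo-2-methylpent-2-ene | CC(C)=CCCBr | starting material
15 | acrolein (prop-2-enal) | C=CC=O | starting material
16 | (4-methylpent-3-en-1-yl)magnesium bromide (formed in situ) | CC(C)=CCC[Mg]Br | intermediate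
17 | rac-7-methylocta-1,6-dien-3-ol | C=CC(O)CCC=C(C)C | intermediate
18 | (1S)-5-methyl-1-[(2R)-oxiran-2-yl]hex-4-en-1-ol | CC(C)=CCC[C@H](O)[C@H]1CO1 | intermediate
19 | 5-methyl-1-[(2R)-oxiran-2-yl]hex-4-en-1-one | CC(C)=CCCC(=O)[C@H]1CO1 | intermediate
20 | lithium 6-methyl-2-[(2R)-oxiran-2-yl]-1-(trimethylsilyl)hept-5-en-2-olate (formed in situ, epimers at C2 of the chain) | C[Si](C)(C)CC([O-])(CCC=C(C)C)[C@H]1CO1.[Li+] | intermediate
21 | trimethyl({6-methyl-2-[(2R)-oxiran-2-yl]-1-(trimethylsilyl)hept-5-en-2-yl}oxy)silane (epimers at the silyloxy carbon) | C[Si](C)(C)CC(O[Si](C)(C)C)(CCC=C(C)C)[C@H]1CO1 | intermediate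
22 | 1-[(2R)-7-{[6-ethyl-4-(methoxymethoxy)-5-methyl-2-oxo-2H-pyran-3-yl]methyl}-4,6-bis(methoxymethoxy)-2-[6-methyl-1-(trimethylsilyl)-2-(trimethylsilyloxy)hept-5-en-2-yl]-2,3-dihydro-1-benzofuran-5-yl]ethanone (epimers at the silyloxy carbon) | C[Si](C)(C)CC(O[Si](C)(C)C)(CCC=C(C)C)[C@H]1Cc2c(OCOC)c(C(C)=O)c(OCOC)c(Cc3c(OCOC)c(C)c(CC)oc3=O)c2O1 | intermediate
23 | 3-{[(2R)-5-acetyl-4,6-dihydroxy-2-(6-methylhepta-1,5-dien-2-yl)-2,3-dihydro-1-benzofuran-7-yl]methyl}-6-ethyl-4-hydroxy-5-methyl-2H-pyran-2-one | C=C(CCC=C(C)C)[C@H]1Cc2c(O)c(C(C)=O)c(O)c(Cc3c(O)c(C)c(CC)oc3=O)c2O1 | target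

Total step count: 12. Longest linear sequence: 6 steps (1, 2, 5, 6, 11, 12; the pyranone branch 3, 4, 5, 6, 11, 12 and the oxirane branch 7, 8, 9, 10, 11, 12 are equally long).

Steps most likely to fail

Step 11. The oxirane carries a quaternary carbon next to the ring and the palladated carbon is flanked by a methoxymethoxy group, so opening of the oxirane by the palladacycle may be too slow. Proto-deiodination or norbornene-retaining termination would then win. Loss of the O–SiMe3 group under the basic conditions, followed by Peterson elimination to an allylic oxirane that Pd(0) ionises, would be a second drain. The fallback completes the side chain after the annulation and uses an uncongested, silicon-free oxirane. It sets out from 18 and 13 and comes back to the route at 23. Epoxy alcohol 18 is silylated (TBSCl, imidazole, DMF) to the tert-butyldimethylsilyl ether F1. F1 and 13 are joined under the Pd/norbornene conditions of step 11 to give the dihydrobenzofuran silyl ether F2. TBAF in THF should release the secondary alcohol F3. Neutral oxidation (TPAP/NMO) should give the ketone F4 without enolising its α-aryloxy stereocentre. The non-basic organocerium reagent from Me3SiCH2MgCl/CeCl3 (THF, −78 °C) should add to this unhindered ketone in preference to the di-ortho-substituted aryl ketone, giving the β-hydroxysilane F5. F5 under the conditions of step 12 should give 23.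

Step 5. The methide may be trapped by a second pyranone (methylene-bis-pyranone), the symmetric resorcinol may be alkylated twice, or attack at the carbon flanked by iodine may be sluggish. The fallback reverses the polarity of the bridging, sets out from 4 and 9 and comes back at 12. Resorcinol 4 is aminomethylated with Eschenmoser's salt (MeCN, rt, 1 equiv) to the Mannich base F6. Heating F6 with pyranone 9 (dioxane, 100 °C) should expel dimethylamine to give an ortho-quinone methide, which the nucleophilic C3 of 9 traps to give 12.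

Step 12. Protic acid may add methanol or HCl to the new 1,1-disubstituted alkene or the trisubstituted alkene, or isomerise them, before the last MOM group has gone. The fallback separates alkene formation from deprotection, sets out from 22 and comes back at 23. TBAF (THF, 0 °C → rt) should cleave the O–SiMe3 bond, and the resulting ammonium alkoxide should undergo base-type (syn) Peterson elimination to the tris-MOM ether F7. The MOM groups are then removed without protic acid by ZnBr2/n-PrSH (CH2Cl2, 0 °C) to give 23.

Further compounds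
F1 | step 11 | tert-butyldimethyl({(1S)-5-methyl-1-[(2R)-oxiran-2-yl]hex-4-en-1-yl}oxy)silane | CC(C)=CCC[C@H](O[Si](C)(C)C(C)(C)C)[C@H]1CO1
F2 | step 11 | 1-[(2R)-2-[(1S)-1-{[tert-butyl(dimethyl)silyl]oxy}-5-methylhex-4-en-1-yl]-7-{[6-ethyl-4-(methoxymethoxy)-5-methyl-2-oxo-2H-pyran-3-yl]methyl}-4,6-bis(methoxymethoxy)-2,3-dihydro-1-benzofuran-5-yl]ethanone | CC(C)=CCC[C@H](O[Si](C)(C)C(C)(C)C)[C@H]1Cc2c(OCOC)c(C(C)=O)c(OCOC)c(Cc3c(OCOC)c(C)c(CC)oc3=O)c2O1
F3 | step 11 | 1-[(2R)-7-{[6-ethyl-4-(methoxymethoxy)-5-methyl-2-oxo-2H-pyran-3-yl]methyl}-2-[(1S)-1-hydroxy-5-methylhex-4-en-1-yl]-4,6-bis(methoxymethoxy)-2,3-dihydro-1-benzofuran-5-yl]ethanone | CC(C)=CCC[C@H](O)[C@H]1Cc2c(OCOC)c(C(C)=O)c(OCOC)c(Cc3c(OCOC)c(C)c(CC)oc3=O)c2O1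
F4 | step 11 | 1-[(2R)-5-acetyl-7-{[6-ethyl-4-(methoxymethoxy)-5-methyl-2-oxo-2H-pyran-3-yl]methyl}-4,6-bis(methoxymethoxy)-2,3-dihydro-1-benzofuran-2-yl]-5-methylhex-4-en-1-one | CC(C)=CCCC(=O)[C@H]1Cc2c(OCOC)c(C(C)=O)c(OCOC)c(Cc3c(OCOC)c(C)c(CC)oc3=O)c2O1
F5 | step 11 | 1-[(2R)-7-{[6-ethyl-4-(methoxymethoxy)-5-methyl-2-oxo-2H-pyran-3-yl]methyl}-2-[2-hydroxy-6-methyl-1-(trimethylsilyl)hept-5-en-2-yl]-4,6-bis(methoxymethoxy)-2,3-dihydro-1-benzofuran-5-yl]ethanone (epimers at the carbinol carbon) | C[Si](C)(C)CC(O)(CCC=C(C)C)[C@H]1Cc2c(OCOC)c(C(C)=O)c(OCOC)c(Cc3c(OCOC)c(C)c(CC)oc3=O)c2O1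
F6 | step 5 | 1-{3-[(dimethylamino)methyl]-2,6-dihydroxy-4-iodophenyl}ethanone | CC(=O)c1c(O)cc(I)c(CN(C)C)c1O
F7 | step 12 | 3-{[(2R)-5-acetyl-4,6-bis(methoxymethoxy)-2-(6-methylhepta-1,5-dien-2-yl)-2,3-dihydro-1-benzofuran-7-yl]methyl}-6-ethyl-4-(methoxymethoxy)-5-methyl-2H-pyran-2-one | C=C(CCC=C(C)C)[C@H]1Cc2c(OCOC)c(C(C)=O)c(OCOC)c(Cc3c(OCOC)c(C)c(CC)oc3=O)c2O1
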